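**Retrosynthetic overview**
- Target 51 comes from undecamer 50 by hydrogenolysis of its 28 benzyl ethers.
- 50 is cut at the four ethers O6(ring C, E, G, I)–C1(ring D, F, H, J). Each is made by palladium-catalysed C–O coupling of an O6 phenol with an aryl chloride block: D–E block 39 three times (rings D/E, F/G, H/I), then J–K block 43.
- The plan rests on ring C (and its copies E, G, I): oxygen on five contiguous carbons C1, C6, C5, C4, C3 and a single CH at C2. A squarate supplies C3–C6 with their oxygens; a 1-(aryloxy)vinyl group supplies C1, C2 and the ether to ring B.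
- Ring order: A–B ether first (C–O coupling, then Dakin oxidation); ring C closed on A–B by cyclobutenone ring expansion; the same sequence on 2,6-bis(benzyloxy)-4-chlorophenol closes ring E of block 39; J–K by Ullmann etherification.

Key step: step 11

**Remarks and assumptions**
- Rings are lettered A to K from the 2,4,6-trihydroxyphenoxy end; in each ring C1 is the carbon bonded to the oxygen coming from the preceding ring.
- The target has no stereocentre. Cyclobutenones 19, 20, 34, 35 are racemic and their stereocentre is lost on ring expansion.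
- Compounds 1, 6, 16 and 40 are taken as purchasable.
- Partially reacted species of steps that repeat one transformation at several equivalent sites (steps 3, 21, 22, 31) are not numbered.

**Route**

Step 1
Reactants: 1 1,3,5-tris(benzyloxy)benzene
Product: 3 2,4,6-tris(benzyloxy)benzaldehyde, via iminium chloride 2 (not isolated)
Conditions: POCl3, DMF, 0 °C to 70 °C; then H2O
Reagents that add atoms: N,N-dimethylformamide CN(C)C=O; water O
Why: Vilsmeier–Haack formylation of the electron-rich triether, whose three free positions are equivalent, so only one aldehyde can form.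

Step 2
Reactants: 3 2,4,6-tris(benzyloxy)benzaldehyde
Product: 5 2,4,6-tris(benzyloxy)phenol, via aryl formate 4 (not isolated)
Conditions: mCPBA, CH2Cl2, 0 °C to rt; aq NaHCO3 wash; then K2CO3 (cat.), MeOH, rt
Reagents that add atoms: mCPBA OOC(=O)c1cccc(Cl)c1
Why: Baeyer–Villiger (Dakin-type) oxidation with migration of the electron-rich aryl group gives the formate, which mild methanolysis cleaves without touching the benzyl ethers.

Step 3
Reactants: 6 4-chloro-2,6-difluorobenzaldehyde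
Product: 7 2,6-bis(benzyloxy)-4-chlorobenzaldehyde
Conditions: BnOH, KOt-Bu, THF, 0 °C to 60 °C
Reagents that add atoms: benzyl alcohol OCc1ccccc1
Why: Twofold nucleophilic aromatic substitution (SNAr) of the fluorides ortho to the formyl group; fluoride leaves far faster than the para chloride, which is kept as the later coupling handle.

Step 4
Reactants: 5 2,4,6-tris(benzyloxy)phenol; 7 2,6-bis(benzyloxy)-4-chlorobenzaldehyde
Product: 8 2,6-bis(benzyloxy)-4-[2,4,6-tris(benzyloxy)phenoxy]benzaldehyde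
Conditions: Pd(OAc)2 (cat.), tBuXPhos (cat.), K3PO4, toluene, 100 °C
Reagents that add atoms: none
Why: Palladium-catalysed C–O coupling (Buchwald–Hartwig etherification) of a di-ortho-substituted phenol with an aryl chloride activated by its para formyl group; the bulky biarylphosphine promotes C–O reductive elimination.

Step 5
Reactants: 8 2,6-bis(benzyloxy)-4-[2,4,6-tris(benzyloxy)phenoxy]benzaldehyde
Product: 10 2,6-bis(benzyloxy)-4-[2,4,6-tris(benzyloxy)phenoxy]phenol (phenol A–B), via aryl formate 9 (not isolated)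
Conditions: mCPBA, CH2Cl2, 0 °C; aq NaHCO3 wash; then K2CO3 (cat.), MeOH, rt
Reagents that add atoms: mCPBA OOC(=O)c1cccc(Cl)c1
Why: Baeyer–Villiger (Dakin-type) oxidation of the 2,6-dialkoxybenzaldehyde turns the formyl carbon into the O4 hydroxyl of ring B.

Step 6
Reactants: 10 phenol A–B
Product: 11 (E)-1,2-dichlorovinyl ether of phenol A–B
Conditions: trichloroethylene, K2CO3, DMF, 70 °C
Reagents that add atoms: trichloroethylene ClC=C(Cl)Cl
Why: Anti addition of the phenoxide to dichloroacetylene formed in situ from trichloroethylene gives the (E)-dichlorovinyl ether, a reaction that accepts 2,6-disubstituted phenols.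

Step 7
Reactants: 11 (E)-1,2-dichlorovinyl ether of phenol A–B
Product: 14 ethynyl ether of phenol A–B, via chloroethynyl ether 12 (not isolated), via lithium acetylide 13 (not isolated)
Conditions: n-BuLi (2.2 equiv), THF, −78 °C to −40 °C; then MeOH, −78 °C
Reagents that add atoms: none
Why: Dehydrochlorination followed by chlorine–lithium exchange gives the lithium aryloxyacetylide, which is protonated to the terminal ynol ether and used at once because aryl ethynyl ethers polymerise on standing.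

Step 8
Reactants: 14 ethynyl ether of phenol A–B
Product: 15 tributyl[1-(A–B aryloxy)ethenyl]stannane
Conditions: Bu3SnH, Pd(PPh3)4 (cat.), THF, 0 °C
Reagents that add atoms: tributyltin hydride CCCC[SnH](CCCC)CCCC
Why: Zerovalent palladium-catalysed syn-hydrostannation of the ynol ether places tin on the oxygen-bearing carbon and gives the 1-aryloxy-1-stannylethene.

Step 9
Reactants: 16 squaric acid
Product: 17 3,4-bis(benzyloxy)cyclobut-3-ene-1,2-dione (dibenzyl squarate)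
Conditions: BnOH, toluene, reflux, Dean–Stark trap
Reagents that add atoms: benzyl alcohol OCc1ccccc1
Why: Azeotropic esterification of the strongly acidic vinylogous diacid with a primary alcohol, as used for other dialkyl squarates.

Step 10
Reactants: 15 tributyl[1-(A–B aryloxy)ethenyl]stannane; 17 dibenzyl squarate
Product: 20 2,3-bis(benzyloxy)-4-(methoxymethoxy)-4-[1-(A–B aryloxy)ethenyl]cyclobut-2-en-1-one (racemic), via vinyllithium 18 (not isolated), via lithium alkoxide 19 (not isolated)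
Conditions: n-BuLi, THF, −78 °C; then 17, −78 °C; then MOMCl, −78 °C to 0 °C
Reagents that add atoms: chloromethyl methyl ether COCCl
Why: Tin–lithium exchange gives the 1-(aryloxy)vinyllithium, which adds 1,2 to one of the two equivalent squarate carbonyls; the tertiary alkoxide is O-alkylated in situ, and the new quaternary carbon is racemic and disappears in step 11.

Step 11
Reactants: 20 4-[1-(A–B aryloxy)ethenyl]-4-(methoxymethoxy)cyclobutenone
Product: 23 A–B–C trimer phenol (ring C: C3–OH free; C6–OMOM; C4 and C5 benzyloxy), via dienylketene 21 (not isolated), via cyclohexadienone 22 (not isolated)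
Conditions: toluene (degassed), 110 °C
Reagents that add atoms: none
Why: Heating opens the cyclobutenone by conrotatory 4π electrocyclic cleavage of its C1–C4 bond to dienylketene 21, and disrotatory 6π electrocyclisation then joins the ketene carbon to the vinyl CH2 (ring C bond C2–C3), closing ring C as cyclohexadienone 22, which enolises to phenol 23. This is the Moore rearrangement of 4-alkenyl-4-alkoxycyclobutenones, known to give polyoxygenated phenols from squarate adducts that carry 1-alkoxyvinyl groups. Ring C is thus closed by a pericyclic 6π closure, and no stereocentre is created; the racemic quaternary carbon of 20 becomes aromatic C6. The step needs torquoselectivity: the vinyl group must rotate inward to lie cis to the ketene, and the donor oxygen of the OMOM group on C4, which rotates outward, secures this. The oxygen pattern is fixed by construction, because the squarate carbons become C3 to C6 (O3 free, O6 as MOM ether) and the enol ether becomes C1–C2 with the ether to ring B.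

Step 12
Reactants: 23 A–B–C trimer phenol
Product: 24 A–B–C trimer with ring C tribenzylated and C6–OMOM
Conditions: BnBr, K2CO3, DMF, rt
Reagents that add atoms: benzyl bromide BrCc1ccccc1
Why: Williamson etherification of the only free phenol (O3, flanked by C2–H).

Step 13
Reactants: 24 A–B–C trimer MOM ether
Product: 25 A–B–C trimer O6 phenol
Conditions: HCl (cat.), MeOH/THF, 45 °C
Reagents that add atoms: none
Why: Acid-catalysed acetal exchange removes the aryl MOM ether; benzyl and diaryl ethers are stable to dilute HCl.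

Step 14
Reactants: 7 2,6-bis(benzyloxy)-4-chlorobenzaldehyde
Product: 27 2,6-bis(benzyloxy)-4-chlorophenol, via aryl formate 26 (not isolated)
Conditions: mCPBA, CH2Cl2, 0 °C to rt; aq NaHCO3 wash; then K2CO3 (cat.), MeOH, rt
Reagents that add atoms: mCPBA OOC(=O)c1cccc(Cl)c1
Why: Baeyer–Villiger (Dakin-type) oxidation; the position of chlorine para to the new hydroxyl is fixed by the starting material, so no halogenation regiochemistry is at stake.

Step 15
Reactants: 27 2,6-bis(benzyloxy)-4-chlorophenol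
Product: 28 1,3-bis(benzyloxy)-5-chloro-2-{[(E)-1,2-dichloroethenyl]oxy}benzene
Conditions: trichloroethylene, K2CO3, DMF, 70 °C
Reagents that add atoms: trichloroethylene ClC=C(Cl)Cl
Why: Same phenoxide addition to in situ dichloroacetylene as in step 6.

Step 16
Reactants: 28 dichlorovinyl ether
Product: 31 1,3-bis(benzyloxy)-5-chloro-2-(ethynyloxy)benzene, via chloroethynyl ether 29 (not isolated), via lithium acetylide 30 (not isolated)
Conditions: n-BuLi (2.1 equiv), THF, −78 °C; then MeOH, −78 °C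
Reagents that add atoms: none
Why: Elimination and chlorine–lithium exchange at the alkynyl chloride are far faster at −78 °C than exchange or ortho-lithiation at the aryl chloride, which is why chloride was chosen as the handle.

Step 17
Reactants: 31 ethynyl ether
Product: 32 tributyl{1-[2,6-bis(benzyloxy)-4-chlorophenoxy]ethenyl}stannane
Conditions: Bu3SnH, Pd(PPh3)4 (cat.), THF, 0 °C
Reagents that add atoms: tributyltin hydride CCCC[SnH](CCCC)CCCC
Why: Palladium-catalysed hydrostannation as in step 8; the aryl chloride does not add to Pd(PPh3)4 at 0 °C.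

Step 18
Reactants: 32 stannane; 17 dibenzyl squarate
Product: 35 2,3-bis(benzyloxy)-4-{1-[2,6-bis(benzyloxy)-4-chlorophenoxy]ethenyl}-4-(methoxymethoxy)cyclobut-2-en-1-one (racemic), via vinyllithium 33 (not isolated), via lithium alkoxide 34 (not isolated)
Conditions: n-BuLi (1.05 equiv), THF, −78 °C; then 17, −78 °C; then MOMCl, −78 °C to 0 °C
Reagents that add atoms: chloromethyl methyl ether COCCl
Why: Tin–lithium exchange, 1,2-addition to the squarate and in situ O-alkylation as in step 10; the racemic quaternary carbon is lost in step 19.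

Step 19
Reactants: 35 cyclobutenone
Product: 38 2,3-bis(benzyloxy)-5-[2,6-bis(benzyloxy)-4-chlorophenoxy]-4-(methoxymethoxy)phenol, via dienylketene 36 (not isolated), via cyclohexadienone 37 (not isolated)
Conditions: toluene (degassed), 110 °C
Reagents that add atoms: none
Why: Moore rearrangement as in step 11 (4π opening with outward rotation of OMOM, 6π closure, enolisation) builds ring E on ring D.

Step 20
Reactants: 38 D–E phenol
Product: 39 block D–E: 1,2,3-tris(benzyloxy)-5-[2,6-bis(benzyloxy)-4-chlorophenoxy]-4-(methoxymethoxy)benzene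
Conditions: BnBr, K2CO3, DMF, rt
Reagents that add atoms: benzyl bromide BrCc1ccccc1
Why: Williamson etherification of the single free phenol.

Step 21
Reactants: 40 5-iodo-1,2,3-trimethoxybenzene
Product: 41 5-iodobenzene-1,2,3-triol
Conditions: BBr3, CH2Cl2, −78 °C to rt; then H2O
Reagents that add atoms: none
Why: Lewis acid cleavage of aryl methyl ethers; the aryl iodide is inert to BBr3.

Step 22
Reactants: 41 5-iodobenzene-1,2,3-triol
Product: 42 1,2,3-tris(benzyloxy)-5-iodobenzene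
Conditions: BnBr, K2CO3, DMF, rt, under argon
Reagents that add atoms: benzyl bromide BrCc1ccccc1
Why: Threefold Williamson etherification, run without air because the pyrogallol is oxidised in base.

Step 23
Reactants: 27 2,6-bis(benzyloxy)-4-chlorophenol; 42 1,2,3-tris(benzyloxy)-5-iodobenzene
Product: 43 block J–K: 1,3-bis(benzyloxy)-5-chloro-2-[3,4,5-tris(benzyloxy)phenoxy]benzene
Conditions: CuI (cat.), picolinic acid (cat.), K3PO4, DMSO, 90 °C
Reagents that add atoms: none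
Why: Ligand-accelerated Ullmann etherification suited to hindered phenols; copper activates the unhindered C–I bond and leaves the C–Cl bond for step 30.

Step 24
Reactants: 25 A–B–C trimer O6 phenol; 39 block D–E
Product: 44 perbenzylated A–E pentamer with ring E C6–OMOM
Conditions: Pd(OAc)2 (cat.), tBuXPhos (cat.), K3PO4, toluene, 100 °C
Reagents that add atoms: none
Why: Palladium-catalysed C–O coupling as in step 4; the chloride of 39 has no ortho substituent, and 39 carries no free hydroxyl, so it cannot couple with itself.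

Step 25
Reactants: 44 A–E pentamer MOM ether
Product: 45 A–E pentamer O6 phenol (ring E)
Conditions: HCl (cat.), MeOH/THF, 45 °C
Reagents that add atoms: none
Why: Acid-catalysed MOM cleavage as in step 13.

Step 26
Reactants: 45 A–E pentamer phenol; 39 block D–E
Product: 46 perbenzylated A–G heptamer with ring G C6–OMOM
Conditions: Pd(OAc)2 (cat.), tBuXPhos (cat.), K3PO4, toluene, 100 °C
Reagents that add atoms: none
Why: Same palladium-catalysed C–O coupling; the reacting phenol has the same local environment as in step 24.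

Step 27
Reactants: 46 A–G heptamer MOM ether
Product: 47 A–G heptamer O6 phenol (ring G)
Conditions: HCl (cat.), MeOH/THF, 45 °C
Reagents that add atoms: none
Why: Acid-catalysed MOM cleavage.

Step 28
Reactants: 47 A–G heptamer phenol; 39 block D–E
Product: 48 perbenzylated A–I nonamer with ring I C6–OMOM
Conditions: Pd(OAc)2 (cat.), tBuXPhos (cat.), K3PO4, toluene, 100 °C
Reagents that add atoms: none
Why: Same palladium-catalysed C–O coupling.

Step 29
Reactants: 48 A–I nonamer MOM ether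
Product: 49 A–I nonamer O6 phenol (ring I)
Conditions: HCl (cat.), MeOH/THF, 45 °C
Reagents that add atoms: none
Why: Acid-catalysed MOM cleavage.

Step 30
Reactants: 49 A–I nonamer phenol; 43 block J–K
Product: 50 perbenzylated undecamer A–K (28 benzyl ethers)
Conditions: Pd(OAc)2 (cat.), tBuXPhos (cat.), K3PO4, toluene, 100 °C
Reagents that add atoms: none
Why: Same palladium-catalysed C–O coupling, now with the chloride of block 43, completes the chain.

Step 31
Reactants: 50 perbenzylated undecamer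
Product: 51 CNP0245174.0
Conditions: H2 (1 atm), Pd(OH)2/C, THF/MeOH, rt; filtration under argon
Reagents that add atoms: none
Why: Hydrogenolysis of all aryl benzyl ethers over palladium; diaryl ethers are inert at room temperature and the air-sensitive polyphenol is handled without oxygen.

**Compound list**

1 | 1,3,5-tris(benzyloxy)benzene | c1(OCc9ccccc9)cc(OCc9ccccc9)cc(OCc9ccccc9)c1 | starting material
2 | N-[2,4,6-tris(benzyloxy)benzylidene]-N-methylmethanaminium chloride | C[N+](C)=Cc1c(OCc9ccccc9)cc(OCc9ccccc9)cc1OCc9ccccc9.[Cl-] | intermediate (not isolated)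
3 | 2,4,6-tris(benzyloxy)benzaldehyde | O=Cc1c(OCc9ccccc9)cc(OCc9ccccc9)cc1OCc9ccccc9 | intermediate
4 | 2,4,6-tris(benzyloxy)phenyl formate | O=COc1c(OCc9ccccc9)cc(OCc9ccccc9)cc1OCc9ccccc9 | intermediate (not isolated)
5 | 2,4,6-tris(benzyloxy)phenol (ring A phenol) | Oc1c(OCc9ccccc9)cc(OCc9ccccc9)cc1OCc9ccccc9 | intermediate
6 | 4-chloro-2,6-difluorobenzaldehyde | O=Cc1c(F)cc(Cl)cc1F | starting material
7 | 2,6-bis(benzyloxy)-4-chlorobenzaldehyde | O=Cc1c(OCc9ccccc9)cc(Cl)cc1OCc9ccccc9 | intermediate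
8 | 2,6-bis(benzyloxy)-4-[2,4,6-tris(benzyloxy)phenoxy]benzaldehyde | O=Cc1c(OCc9ccccc9)cc(Oc2c(OCc9ccccc9)cc(OCc9ccccc9)cc2OCc9ccccc9)cc1OCc9ccccc9 | intermediate
9 | 2,6-bis(benzyloxy)-4-[2,4,6-tris(benzyloxy)phenoxy]phenyl formate | O=COc1c(OCc9ccccc9)cc(Oc2c(OCc9ccccc9)cc(OCc9ccccc9)cc2OCc9ccccc9)cc1OCc9ccccc9 | intermediate (not isolated)
10 | 2,6-bis(benzyloxy)-4-[2,4,6-tris(benzyloxy)phenoxy]phenol (phenol A–B) | Oc1c(OCc9ccccc9)cc(Oc2c(OCc9ccccc9)cc(OCc9ccccc9)cc2OCc9ccccc9)cc1OCc9ccccc9 | intermediate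
11 | 1,3-bis(benzyloxy)-2-{[(E)-1,2-dichloroethenyl]oxy}-5-[2,4,6-tris(benzyloxy)phenoxy]benzene | Cl/C=C(/Cl)Oc1c(OCc9ccccc9)cc(Oc2c(OCc9ccccc9)cc(OCc9ccccc9)cc2OCc9ccccc9)cc1OCc9ccccc9 | intermediate
12 | 1,3-bis(benzyloxy)-2-[(chloroethynyl)oxy]-5-[2,4,6-tris(benzyloxy)phenoxy]benzene | ClC#COc1c(OCc9ccccc9)cc(Oc2c(OCc9ccccc9)cc(OCc9ccccc9)cc2OCc9ccccc9)cc1OCc9ccccc9 | intermediate (not isolated)
13 | lithium {2,6-bis(benzyloxy)-4-[2,4,6-tris(benzyloxy)phenoxy]phenoxy}ethynide | [Li]C#COc1c(OCc9ccccc9)cc(Oc2c(OCc9ccccc9)cc(OCc9ccccc9)cc2OCc9ccccc9)cc1OCc9ccccc9 | intermediate (not isolated)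
14 | 1,3-bis(benzyloxy)-2-(ethynyloxy)-5-[2,4,6-tris(benzyloxy)phenoxy]benzene | C#COc1c(OCc9ccccc9)cc(Oc2c(OCc9ccccc9)cc(OCc9ccccc9)cc2OCc9ccccc9)cc1OCc9ccccc9 | intermediate
15 | tributyl(1-{2,6-bis(benzyloxy)-4-[2,4,6-tris(benzyloxy)phenoxy]phenoxy}ethenyl)stannane | C=C(Oc1c(OCc9ccccc9)cc(Oc2c(OCc9ccccc9)cc(OCc9ccccc9)cc2OCc9ccccc9)cc1OCc9ccccc9)[Sn](CCCC)(CCCC)CCCC | intermediate
16 | squaric acid (3,4-dihydroxycyclobut-3-ene-1,2-dione) | OC1=C(O)C(=O)C1=O | starting material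
17 | 3,4-bis(benzyloxy)cyclobut-3-ene-1,2-dione (dibenzyl squarate) | O=C1C(=O)C(OCc9ccccc9)=C1OCc9ccccc9 | intermediate
18 | (1-{2,6-bis(benzyloxy)-4-[2,4,6-tris(benzyloxy)phenoxy]phenoxy}ethenyl)lithium | [Li]C(=C)Oc1c(OCc9ccccc9)cc(Oc2c(OCc9ccccc9)cc(OCc9ccccc9)cc2OCc9ccccc9)cc1OCc9ccccc9 | intermediate (not isolated)
19 | lithium 2,3-bis(benzyloxy)-1-[1-(A–B aryloxy)ethenyl]-4-oxocyclobut-2-en-1-olate (racemic) | C=C(Oc1c(OCc9ccccc9)cc(Oc2c(OCc9ccccc9)cc(OCc9ccccc9)cc2OCc9ccccc9)cc1OCc9ccccc9)C8(O[Li])C(OCc9ccccc9)=C(OCc9ccccc9)C8=O | intermediate (not isolated)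
20 | 2,3-bis(benzyloxy)-4-(1-{2,6-bis(benzyloxy)-4-[2,4,6-tris(benzyloxy)phenoxy]phenoxy}ethenyl)-4-(methoxymethoxy)cyclobut-2-en-1-one (racemic) | C=C(Oc1c(OCc9ccccc9)cc(Oc2c(OCc9ccccc9)cc(OCc9ccccc9)cc2OCc9ccccc9)cc1OCc9ccccc9)C8(OCOC)C(OCc9ccccc9)=C(OCc9ccccc9)C8=O | intermediate
21 | (3Z)-2,3-bis(benzyloxy)-5-(A–B aryloxy)-4-(methoxymethoxy)hexa-1,3,5-trien-1-one (dienylketene) | O=C=C(OCc9ccccc9)/C(OCc9ccccc9)=C(/OCOC)C(=C)Oc1c(OCc9ccccc9)cc(Oc2c(OCc9ccccc9)cc(OCc9ccccc9)cc2OCc9ccccc9)cc1OCc9ccccc9 | intermediate (not isolated)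
22 | 2,3-bis(benzyloxy)-5-(A–B aryloxy)-4-(methoxymethoxy)cyclohexa-2,4-dien-1-one | O=C1CC(Oc2c(OCc9ccccc9)cc(Oc3c(OCc9ccccc9)cc(OCc9ccccc9)cc3OCc9ccccc9)cc2OCc9ccccc9)=C(OCOC)C(OCc9ccccc9)=C1OCc9ccccc9 | intermediate (not isolated)
23 | 2,3-bis(benzyloxy)-5-{2,6-bis(benzyloxy)-4-[2,4,6-tris(benzyloxy)phenoxy]phenoxy}-4-(methoxymethoxy)phenol (A–B–C trimer, ring C C3–OH free, C6–OMOM) | C(c9ccccc9)Oc1cc(OCc9ccccc9)c(Oc2cc(OCc9ccccc9)c(Oc3cc(O)c(OCc9ccccc9)c(OCc9ccccc9)c3OCOC)c(OCc9ccccc9)c2)c(OCc9ccccc9)c1 | intermediate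
24 | 1,2,3-tris(benzyloxy)-5-{2,6-bis(benzyloxy)-4-[2,4,6-tris(benzyloxy)phenoxy]phenoxy}-4-(methoxymethoxy)benzene | C(c9ccccc9)Oc1cc(OCc9ccccc9)c(Oc2cc(OCc9ccccc9)c(Oc3cc(OCc9ccccc9)c(OCc9ccccc9)c(OCc9ccccc9)c3OCOC)c(OCc9ccccc9)c2)c(OCc9ccccc9)c1 | intermediate
25 | 2,3,4-tris(benzyloxy)-6-{2,6-bis(benzyloxy)-4-[2,4,6-tris(benzyloxy)phenoxy]phenoxy}phenol (A–B–C trimer, free O6–H) | C(c9ccccc9)Oc1cc(OCc9ccccc9)c(Oc2cc(OCc9ccccc9)c(Oc3cc(OCc9ccccc9)c(OCc9ccccc9)c(OCc9ccccc9)c3O)c(OCc9ccccc9)c2)c(OCc9ccccc9)c1 | intermediate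
26 | 2,6-bis(benzyloxy)-4-chlorophenyl formate | O=COc1c(OCc9ccccc9)cc(Cl)cc1OCc9ccccc9 | intermediate (not isolated)
27 | 2,6-bis(benzyloxy)-4-chlorophenol | Oc1c(OCc9ccccc9)cc(Cl)cc1OCc9ccccc9 | intermediate
28 | 1,3-bis(benzyloxy)-5-chloro-2-{[(E)-1,2-dichloroethenyl]oxy}benzene | Cl/C=C(/Cl)Oc1c(OCc9ccccc9)cc(Cl)cc1OCc9ccccc9 | intermediate
29 | 1,3-bis(benzyloxy)-5-chloro-2-[(chloroethynyl)oxy]benzene | ClC#COc1c(OCc9ccccc9)cc(Cl)cc1OCc9ccccc9 | intermediate (not isolated)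
30 | lithium [2,6-bis(benzyloxy)-4-chlorophenoxy]ethynide | [Li]C#COc1c(OCc9ccccc9)cc(Cl)cc1OCc9ccccc9 | intermediate (not isolated)
31 | 1,3-bis(benzyloxy)-5-chloro-2-(ethynyloxy)benzene | C#COc1c(OCc9ccccc9)cc(Cl)cc1OCc9ccccc9 | intermediate
32 | tributyl{1-[2,6-bis(benzyloxy)-4-chlorophenoxy]ethenyl}stannane | C=C(Oc1c(OCc9ccccc9)cc(Cl)cc1OCc9ccccc9)[Sn](CCCC)(CCCC)CCCC | intermediate
33 | {1-[2,6-bis(benzyloxy)-4-chlorophenoxy]ethenyl}lithium | [Li]C(=C)Oc1c(OCc9ccccc9)cc(Cl)cc1OCc9ccccc9 | intermediate (not isolated)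
34 | lithium 2,3-bis(benzyloxy)-1-{1-[2,6-bis(benzyloxy)-4-chlorophenoxy]ethenyl}-4-oxocyclobut-2-en-1-olate (racemic) | C=C(Oc1c(OCc9ccccc9)cc(Cl)cc1OCc9ccccc9)C8(O[Li])C(OCc9ccccc9)=C(OCc9ccccc9)C8=O | intermediate (not isolated)
35 | 2,3-bis(benzyloxy)-4-{1-[2,6-bis(benzyloxy)-4-chlorophenoxy]ethenyl}-4-(methoxymethoxy)cyclobut-2-en-1-one (racemic) | C=C(Oc1c(OCc9ccccc9)cc(Cl)cc1OCc9ccccc9)C8(OCOC)C(OCc9ccccc9)=C(OCc9ccccc9)C8=O | intermediate
36 | (3Z)-2,3-bis(benzyloxy)-5-[2,6-bis(benzyloxy)-4-chlorophenoxy]-4-(methoxymethoxy)hexa-1,3,5-trien-1-one | O=C=C(OCc9ccccc9)/C(OCc9ccccc9)=C(/OCOC)C(=C)Oc1c(OCc9ccccc9)cc(Cl)cc1OCc9ccccc9 | intermediate (not isolated)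
37 | 2,3-bis(benzyloxy)-5-[2,6-bis(benzyloxy)-4-chlorophenoxy]-4-(methoxymethoxy)cyclohexa-2,4-dien-1-one | O=C1CC(Oc2c(OCc9ccccc9)cc(Cl)cc2OCc9ccccc9)=C(OCOC)C(OCc9ccccc9)=C1OCc9ccccc9 | intermediate (not isolated)
38 | 2,3-bis(benzyloxy)-5-[2,6-bis(benzyloxy)-4-chlorophenoxy]-4-(methoxymethoxy)phenol | Clc1cc(OCc9ccccc9)c(Oc2cc(O)c(OCc9ccccc9)c(OCc9ccccc9)c2OCOC)c(OCc9ccccc9)c1 | intermediate
39 | 1,2,3-tris(benzyloxy)-5-[2,6-bis(benzyloxy)-4-chlorophenoxy]-4-(methoxymethoxy)benzene (block D–E) | Clc1cc(OCc9ccccc9)c(Oc2cc(OCc9ccccc9)c(OCc9ccccc9)c(OCc9ccccc9)c2OCOC)c(OCc9ccccc9)c1 | intermediate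
40 | 5-iodo-1,2,3-trimethoxybenzene | COc1cc(I)cc(OC)c1OC | starting material
41 | 5-iodobenzene-1,2,3-triol | Oc1cc(I)cc(O)c1O | intermediate
42 | 1,2,3-tris(benzyloxy)-5-iodobenzene | Ic1cc(OCc9ccccc9)c(OCc9ccccc9)c(OCc9ccccc9)c1 | intermediate
43 | 1,3-bis(benzyloxy)-5-chloro-2-[3,4,5-tris(benzyloxy)phenoxy]benzene (block J–K) | Clc1cc(OCc9ccccc9)c(Oc2cc(OCc9ccccc9)c(OCc9ccccc9)c(OCc9ccccc9)c2)c(OCc9ccccc9)c1 | intermediate
44 | perbenzylated A–E pentamer, ring E C6–OMOM | C(c9ccccc9)Oc1cc(OCc9ccccc9)c(Oc2cc(OCc9ccccc9)c(Oc3cc(OCc9ccccc9)c(OCc9ccccc9)c(OCc9ccccc9)c3Oc3cc(OCc9ccccc9)c(Oc4cc(OCc9ccccc9)c(OCc9ccccc9)c(OCc9ccccc9)c4OCOC)c(OCc9ccccc9)c3)c(OCc9ccccc9)c2)c(OCc9ccccc9)c1 | intermediate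
45 | perbenzylated A–E pentamer, ring E C6–OH | C(c9ccccc9)Oc1cc(OCc9ccccc9)c(Oc2cc(OCc9ccccc9)c(Oc3cc(OCc9ccccc9)c(OCc9ccccc9)c(OCc9ccccc9)c3Oc3cc(OCc9ccccc9)c(Oc4cc(OCc9ccccc9)c(OCc9ccccc9)c(OCc9ccccc9)c4O)c(OCc9ccccc9)c3)c(OCc9ccccc9)c2)c(OCc9ccccc9)c1 | intermediate
46 | perbenzylated A–G heptamer, ring G C6–OMOM | C(c9ccccc9)Oc1cc(OCc9ccccc9)c(Oc2cc(OCc9ccccc9)c(Oc3cc(OCc9ccccc9)c(OCc9ccccc9)c(OCc9ccccc9)c3Oc3cc(OCc9ccccc9)c(Oc4cc(OCc9ccccc9)c(OCc9ccccc9)c(OCc9ccccc9)c4Oc4cc(OCc9ccccc9)c(Oc5cc(OCc9ccccc9)c(OCc9ccccc9)c(OCc9ccccc9)c5OCOC)c(OCc9ccccc9)c4)c(OCc9ccccc9)c3)c(OCc9ccccc9)c2)c(OCc9ccccc9)c1 | intermediate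
47 | perbenzylated A–G heptamer, ring G C6–OH | C(c9ccccc9)Oc1cc(OCc9ccccc9)c(Oc2cc(OCc9ccccc9)c(Oc3cc(OCc9ccccc9)c(OCc9ccccc9)c(OCc9ccccc9)c3Oc3cc(OCc9ccccc9)c(Oc4cc(OCc9ccccc9)c(OCc9ccccc9)c(OCc9ccccc9)c4Oc4cc(OCc9ccccc9)c(Oc5cc(OCc9ccccc9)c(OCc9ccccc9)c(OCc9ccccc9)c5O)c(OCc9ccccc9)c4)c(OCc9ccccc9)c3)c(OCc9ccccc9)c2)c(OCc9ccccc9)c1 | intermediate
48 | perbenzylated A–I nonamer, ring I C6–OMOM | C(c9ccccc9)Oc1cc(OCc9ccccc9)c(Oc2cc(OCc9ccccc9)c(Oc3cc(OCc9ccccc9)c(OCc9ccccc9)c(OCc9ccccc9)c3Oc3cc(OCc9ccccc9)c(Oc4cc(OCc9ccccc9)c(OCc9ccccc9)c(OCc9ccccc9)c4Oc4cc(OCc9ccccc9)c(Oc5cc(OCc9ccccc9)c(OCc9ccccc9)c(OCc9ccccc9)c5Oc5cc(OCc9ccccc9)c(Oc6cc(OCc9ccccc9)c(OCc9ccccc9)c(OCc9ccccc9)c6OCOC)c(OCc9ccccc9)c5)c(OCc9ccccc9)c4)c(OCc9ccccc9)c3)c(OCc9ccccc9)c2)c(OCc9ccccc9)c1 | intermediate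
49 | perbenzylated A–I nonamer, ring I C6–OH | C(c9ccccc9)Oc1cc(OCc9ccccc9)c(Oc2cc(OCc9ccccc9)c(Oc3cc(OCc9ccccc9)c(OCc9ccccc9)c(OCc9ccccc9)c3Oc3cc(OCc9ccccc9)c(Oc4cc(OCc9ccccc9)c(OCc9ccccc9)c(OCc9ccccc9)c4Oc4cc(OCc9ccccc9)c(Oc5cc(OCc9ccccc9)c(OCc9ccccc9)c(OCc9ccccc9)c5Oc5cc(OCc9ccccc9)c(Oc6cc(OCc9ccccc9)c(OCc9ccccc9)c(OCc9ccccc9)c6O)c(OCc9ccccc9)c5)c(OCc9ccccc9)c4)c(OCc9ccccc9)c3)c(OCc9ccccc9)c2)c(OCc9ccccc9)c1 | intermediate
50 | perbenzylated undecamer A–K (all 28 hydroxyls of the target as benzyl ethers) | C(c9ccccc9)Oc1cc(OCc9ccccc9)c(Oc2cc(OCc9ccccc9)c(Oc3cc(OCc9ccccc9)c(OCc9ccccc9)c(OCc9ccccc9)c3Oc3cc(OCc9ccccc9)c(Oc4cc(OCc9ccccc9)c(OCc9ccccc9)c(OCc9ccccc9)c4Oc4cc(OCc9ccccc9)c(Oc5cc(OCc9ccccc9)c(OCc9ccccc9)c(OCc9ccccc9)c5Oc5cc(OCc9ccccc9)c(Oc6cc(OCc9ccccc9)c(OCc9ccccc9)c(OCc9ccccc9)c6Oc6cc(OCc9ccccc9)c(Oc7cc(OCc9ccccc9)c(OCc9ccccc9)c(OCc9ccccc9)c7)c(OCc9ccccc9)c6)c(OCc9ccccc9)c5)c(OCc9ccccc9)c4)c(OCc9ccccc9)c3)c(OCc9ccccc9)c2)c(OCc9ccccc9)c1 | intermediate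
51 | CNP0245174.0 (undecameric fuhalol-type phlorotannin, no stereocentres) | Oc1cc(O)c(Oc2cc(O)c(Oc3cc(O)c(O)c(O)c3Oc3cc(O)c(Oc4cc(O)c(O)c(O)c4Oc4cc(O)c(Oc5cc(O)c(O)c(O)c5Oc5cc(O)c(Oc6cc(O)c(O)c(O)c6Oc6cc(O)c(Oc7cc(O)c(O)c(O)c7)c(O)c6)c(O)c5)c(O)c4)c(O)c3)c(O)c2)c(O)c1 | target

**Step count and risk**

Total step count: 31. Longest linear sequence: 19 steps (1, 2, 4 to 8, 10 to 13, 24 to 31).

Steps most likely to fail:

1. Step 24 (the same concern holds for steps 26, 28 and 30). Oxidative addition into the electron-rich chloride, or C–O reductive elimination from a palladium centre that carries the congested 2-aryloxy-6-benzyloxy phenoxide, may be too slow, so that reduction of the chloride and catalyst decay take over. The fallback sets out from block 39 and phenol 25 and changes the coupling from a halide/palladium process to an oxidative boron/copper process. Miyaura borylation of 39 (Pd2(dba)3, XPhos, B2pin2, KOAc, dioxane, 100 °C) should give the pinacol boronate F1. Oxidative cleavage of the pinacol ester (NaIO4, NH4OAc, acetone/water, rt) should give the boronic acid F2. Chan–Lam–Evans etherification of 25 with F2 (Cu(OAc)2, pyridine, 4 Å molecular sieves, CH2Cl2, air, rt), a method that accepts di-ortho-substituted phenols, returns to the route at 44.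

2. Step 10. The hindered tertiary lithium alkoxide 19 may resist O-alkylation by MOMCl at low temperature and fragment by retro-addition on warming, and the 1-(aryloxy)vinyllithium may decay by α-elimination if addition is slow. The fallback sets out from alkoxide 19 (made from 15 and 17 as in step 10) and drops the MOM group. Quenching at −78 °C with AcOH gives the tertiary alcohol F3. Thermolysis (toluene, 110 °C, degassed) by the same ring expansion, through the hydroxy dienylketene F4 and the cyclohexadienone F5, gives the hydroquinone F6 with O3–H and O6–H free. Selective Williamson benzylation of the less hindered O3–H, which is flanked by C2–H (BnBr 1 equiv, K2CO3, acetone, rt), returns to the route at 25, bypassing 20, 23 and 24.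

3. Step 11. At 110 °C the electron-rich dienylketene may be diverted by dimerisation, by addition of adventitious nucleophiles or by cycloaddition with the enol ether before the 6π closure, and the enol ether may cleave. The fallback sets out from iodide 42 and phenol 10 and brings ring C in as a preformed arene. Vilsmeier–Haack formylation of 42 (POCl3, DMF, 80 °C; then H2O), through the iminium chloride F7, can occur only ortho to iodine and should give 6-iodo-2,3,4-tris(benzyloxy)benzaldehyde F8. Ullmann etherification of 10 with F8 (CuI, picolinic acid, K3PO4, DMSO, 90 °C), helped by the ortho formyl group, should give the diaryl ether aldehyde F9. Baeyer–Villiger oxidation (mCPBA, CH2Cl2, 0 °C) to the aryl formate F10 and methanolysis (K2CO3 cat., MeOH) turn the formyl carbon into O6–H and return to the route at 25.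

**Further compounds**

F1 | step 24 | 2-{3,5-bis(benzyloxy)-4-[3,4,5-tris(benzyloxy)-2-(methoxymethoxy)phenoxy]phenyl}-4,4,5,5-tetramethyl-1,3,2-dioxaborolane | CC1(C)OB(OC1(C)C)c1cc(OCc9ccccc9)c(Oc2cc(OCc9ccccc9)c(OCc9ccccc9)c(OCc9ccccc9)c2OCOC)c(OCc9ccccc9)c1
F2 | step 24 | {3,5-bis(benzyloxy)-4-[3,4,5-tris(benzyloxy)-2-(methoxymethoxy)phenoxy]phenyl}boronic acid | OB(O)c1cc(OCc9ccccc9)c(Oc2cc(OCc9ccccc9)c(OCc9ccccc9)c(OCc9ccccc9)c2OCOC)c(OCc9ccccc9)c1
F3 | step 10 | 2,3-bis(benzyloxy)-4-hydroxy-4-(1-{2,6-bis(benzyloxy)-4-[2,4,6-tris(benzyloxy)phenoxy]phenoxy}ethenyl)cyclobut-2-en-1-one (racemic) | C=C(Oc1c(OCc9ccccc9)cc(Oc2c(OCc9ccccc9)cc(OCc9ccccc9)cc2OCc9ccccc9)cc1OCc9ccccc9)C8(O)C(OCc9ccccc9)=C(OCc9ccccc9)C8=O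
F4 | step 10 | (3Z)-2,3-bis(benzyloxy)-4-hydroxy-5-(A–B aryloxy)hexa-1,3,5-trien-1-one | O=C=C(OCc9ccccc9)/C(OCc9ccccc9)=C(/O)C(=C)Oc1c(OCc9ccccc9)cc(Oc2c(OCc9ccccc9)cc(OCc9ccccc9)cc2OCc9ccccc9)cc1OCc9ccccc9
F5 | step 10 | 2,3-bis(benzyloxy)-4-hydroxy-5-(A–B aryloxy)cyclohexa-2,4-dien-1-one | O=C1CC(Oc2c(OCc9ccccc9)cc(Oc3c(OCc9ccccc9)cc(OCc9ccccc9)cc3OCc9ccccc9)cc2OCc9ccccc9)=C(O)C(OCc9ccccc9)=C1OCc9ccccc9
F6 | step 10 | 2,3-bis(benzyloxy)-5-{2,6-bis(benzyloxy)-4-[2,4,6-tris(benzyloxy)phenoxy]phenoxy}benzene-1,4-diol | C(c9ccccc9)Oc1cc(OCc9ccccc9)c(Oc2cc(OCc9ccccc9)c(Oc3cc(O)c(OCc9ccccc9)c(OCc9ccccc9)c3O)c(OCc9ccccc9)c2)c(OCc9ccccc9)c1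
F7 | step 11 | N-[2,3,4-tris(benzyloxy)-6-iodobenzylidene]-N-methylmethanaminium chloride | C[N+](C)=Cc1c(I)cc(OCc9ccccc9)c(OCc9ccccc9)c1OCc9ccccc9.[Cl-]
F8 | step 11 | 6-iodo-2,3,4-tris(benzyloxy)benzaldehyde | O=Cc1c(I)cc(OCc9ccccc9)c(OCc9ccccc9)c1OCc9ccccc9
F9 | step 11 | 2,3,4-tris(benzyloxy)-6-{2,6-bis(benzyloxy)-4-[2,4,6-tris(benzyloxy)phenoxy]phenoxy}benzaldehyde | O=Cc1c(Oc2c(OCc9ccccc9)cc(Oc3c(OCc9ccccc9)cc(OCc9ccccc9)cc3OCc9ccccc9)cc2OCc9ccccc9)cc(OCc9ccccc9)c(OCc9ccccc9)c1OCc9ccccc9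
F10 | step 11 | 2,3,4-tris(benzyloxy)-6-{2,6-bis(benzyloxy)-4-[2,4,6-tris(benzyloxy)phenoxy]phenoxy}phenyl formate | O=COc1c(Oc2c(OCc9ccccc9)cc(Oc3c(OCc9ccccc9)cc(OCc9ccccc9)cc3OCc9ccccc9)cc2OCc9ccccc9)cc(OCc9ccccc9)c(OCc9ccccc9)c1OCc9ccccc9
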